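## Structural features

The target is a xenicane-type diterpenoid in which a 3,4-dihydro-2H-pyran (C1, O2, C3=C4, C4a, C11a) is trans-fused through C4a–C11a to a nine-membered carbocycle (C4a, C5 to C11, C11a). The carbocycle carries an exocyclic methylene on C11 and a trisubstituted epoxide at C7–C8 (methyl on C7) whose two ring bonds (to C6 and C9) are cis, so it derives from a Z-alkene. C1 is an acetal carbon with an acetoxy group trans to the C11a–C11 bond, and C4 carries a side chain that begins with the acetoxy stereocentre C12 and ends in an E-configured methyl 2-methylbut-2-enoate (C13 to C15). The six stereocentres (1R, 4aS, 7S, 8R, 11aR, 12S) form three groups: C1/C11a/C4a are contiguous on the pyran, C7/C8 lie across the medium ring, and C12 stands outside both rings next to the sp2 carbon C4. The fragile sites are the acyloxy acetal at C1, the enol ether C3=C4 with its allylic C12 acetate, the acid-labile epoxide, and the allylic C11a hydrogen, which becomes epimerisable whenever C1 is a free aldehyde. The real difficulty is the nine-membered ring with its Z-trisubstituted C7=C8 unit, followed by the need to tell four π-systems apart late in the synthesis. The key step exploits the chain C11–C10–C9–C8=C7, which is a γ,δ-unsaturated ketone once C11 is a carbonyl, together with the fact that C11, C7 with its methyl, C6, C5, C4a and C11a map onto the ring of carvone and C4/C3/C12 onto its isopropenyl group.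

## Logic of the disconnections

28 to 26 + 27. The C14=C15 double bond is cut (cross-metathesis). It is the most remote and least hindered π-bond; cutting it reduces the side chain to a terminal vinyl group on 26 and leaves 27 as a commodity partner. The forward step must engage only the monosubstituted alkene, leave C11=CH2, C3=C4 and the epoxide alone, and give the E-enoate.

26 to 25 to 23. The C12 acetyl group is removed and the C12–C13 bond is cut (allyl addition to the C12 aldehyde). C12 is the only stereocentre outside the rings, so it is best set by a chiral reagent on a planar aldehyde. The cut also returns C3=C4 to conjugation with a carbonyl group, which protects the enol ether. The forward step must add 1,2 to a vinylogous formate without Lewis acid (epoxide, acyloxy acetal) and from the Si face.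

23 to 22. The two C–O bonds of the epoxide are cut, giving the Z-alkene C7=C8. The epoxide is the most acid-sensitive group, so it is introduced after all acidic operations but before C3=C4 loses its deactivating carbonyl. The forward step needs site selectivity for the trisubstituted alkene over C11=CH2 and facial selectivity on a medium ring.

22 to 21 to 19 (through 20). The acetyl group on the C1 oxygen is removed, the O2–C1 bond is opened to 20, and the three aldehydes are reduced to 19. A 1-acyloxy-dihydropyran-4-carbaldehyde is the trapped ring tautomer of a trialdehyde in which C3 and C12 are the two formyl groups of a malondialdehyde unit on C4. The pyran, the C1 stereocentre and the C3=C4 bond vanish together, and C3 and C12 become equivalent, so they never need to be differentiated. The forward step needs three oxidations in one operation without enolising C1–C11a towards the C11 methylene, and an acylation that fixes the ring form with the C1 oxygen trans to C11.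

19 to 18 to 17. The protecting groups are restored and the C11=CH2 bond is cut to the C11 ketone. This uncovers the γ,δ-unsaturated ketone C11(=O)–C10–C9–C8=C7. The forward methylenation must be non-basic, because C11a is α to the ketone and β to a silyloxy group.

17 to 16. The C9–C10 bond is cut and the O–C7 bond restored (retro-Claisen). The nine-membered ring contracts to a seven-membered cyclic enol ether; the Z-alkene becomes a vinyl group on a tertiary ether carbon whose configuration does not matter. The forward step must give Z geometry and must outrun isomerisation or hydrolysis of the enol ether.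

16 to 15 to 14. The exocyclic carbon C10 is removed (lactone carbonyl at C11) and the ring oxygen is taken out from between C11 and C7 (retro-Baeyer–Villiger). The oxepane is traced to a cyclohexanone made of C11, C7, C6, C5, C4a and C11a. The forward steps need a base-free lactone methylenation and oxygen insertion on the C7 side without epoxidation. The last demand is met by design: the C4 unit is carried as a saturated, symmetric 1,3-dioxane and not as an allylic ether with a 1,1-disubstituted alkene, so 14 contains no alkene other than the vinyl group.

14 to 13 to 10 + 11. The vinyl group is rehydrated to the carbinol and the C7–C8 bond is cut (aldol). The enone of 10 serves as a regiodefined enolate precursor. The forward steps need conjugate hydride delivery, an aldol at a fully substituted enolate carbon, and an elimination that can only form the terminal alkene.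

10 to 9 to 7. The silyl group is removed and the C11a–C1 bond is cut (hydroxymethylation of the kinetic enolate). The C11a stereocentre is thereby derived from C4a. The forward step needs α′-deprotonation and attack anti to the neighbouring substituent.

7 to 6 to 4 to 2 to 1. The acetonide is removed, the C3–O bond is cut (hydroboration of the 1,1-disubstituted alkene), and the C12–O bond is cut (acetate for chloride, chloride from allylic chlorination). This arrives at 1, which supplies C4a in the required absolute configuration and all six ring carbons. The forward hydroboration must prefer the alkene to the enone carbonyl.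

## Other disconnections considered

Alternative 1: The cut is O2–C1 together with C4a–C11a. In the forward sense the dioxinone A1 is heated and loses acetone. The resulting acylketene is captured by the C3 hydroxyl (O2–C1). The C11a enol of the new β-keto ester then adds across the thirteen-membered ring to C4a of the unsaturated nitrile (C4a–C11a), giving A2.
- In its favour: two bonds and both rings form in one reagent-free thermal operation. Acylketene lactonisation needs no activating agent. The epoxide is set on an open chain. The nine-membered ring is closed transannularly and not end to end.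
- Against it here: the relative configuration of C4a, C11a and C4, and above all their relation to the remote epoxide, would rest on the conformation of a flexible macrocycle. A2 also has the wrong oxidation pattern: C1 is a lactone, C11 is the ketone of an acidic β-keto lactone that is hard to methylenate, and C4 is a saturated nitrile. C3=C4, C12 and the C1 acetal would need several redox steps with the epoxide present.
- Comparison: on skeleton construction the alternative is the better plan (two rings against one). On mechanism the two are equal in being thermal and reagent-free, but the Claisen has one selectivity issue (E/Z, fixed by ring constraint) where the transannular Michael has three. On step economy the alternative is probably shorter up to the bicycle and longer after it, so no clear gain is expected.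

Alternative 2: The cut is C5–C6. In the forward sense zerovalent palladium, for example Pd(PPh3)4, ionises the C8 carbonate of A3 to a π-allyl complex over C6–C7–C8. The C5 bis(phenylsulfonyl) carbanion attacks the C6 terminus, giving A4.
- In its favour: the conditions are mild and catalytic. Both C8 epimers converge, which equals the convergence of the C7 epimers in the chosen plan. The pyran acetal with C1, C4a, C11a and the C11 methylene is already complete, which is better than the chosen plan, where the pyran is built after the ring.
- Against it here: this is an end-to-end closure of a nine-membered ring, with entropic and transannular penalties, high dilution, and competition from attack at C8 (seven-membered ring). Z geometry requires reaction through the anti π-allyl isomer, which the C7 methyl favours but does not enforce. Two sulfonyl groups must be removed reductively beside an acetal and an enol ether, C4 still lacks the C12 carbon, and the C1 methoxy group must be exchanged for acetoxy.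
- Comparison: on structure the alternative is more convergent. On mechanism the catalyst-controlled regio- and geometric selectivity is less certain than the ring-enforced outcome of the rearrangement. On step economy the two should be similar, because desulfonylation, C12 introduction and acetal exchange offset the shorter ring construction.

Alternative 3: The cut is C6–C7. In the forward sense 9-BBN adds to the C4a vinyl group of A5 (boron on C6). PdCl2(dppf) with base then couples the alkylborane with the (Z)-C7 iodide within the molecule, giving A6.
- In its favour: the Z geometry is preset in the iodoalkene and transferred with retention, so on geometric certainty the alternative is the better plan. The C4 ester is already at a useful oxidation level for C12, which equals the late C12 aldehyde of the chosen plan.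
- Against it here: this is again an end-to-end nine-ring closure (dilution, protodeboronation, β-hydride elimination). A5 needs an independent asymmetric synthesis of the trans-disubstituted pyran and a geometrically pure trisubstituted iodoalkene. After closure the dioxolane must be removed with acid beside a methyl acetal and an enol ether, followed by methylenation, ester-to-aldehyde adjustment and acetal exchange.
- Comparison: both plans reach a Z-cyclononene fused to the pyran. The alternative has the pyran early and a shorter longest linear sequence through convergence, which is its advantage. The chosen plan takes its stereocentres from the chiral pool and needs no metal or stoichiometric borane for ring formation. Total step counts are expected to be similar.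

Key step: step 11

Remark on the chemistry: the aldol of step 7 is assumed to give both configurations at C7 and at the carbinol carbon; 13 to 16 are carried as these mixtures (SMILES left open at those centres), because step 8 removes the carbinol centre and step 11 the C7 centre.

## Route

Step 1
Reactants: 1 (S)-carvone
Product: 2 (5S)-5-(3-chloroprop-1-en-2-yl)-2-methylcyclohex-2-en-1-one (10-chlorocarvone)
Conditions: Ca(OCl)2, CO2 (dry ice), CH2Cl2/H2O, 0 °C
Reagents that add atoms: calcium hypochlorite, [Ca+2].[O-]Cl.[O-]Cl
Why: Ene-type allylic chlorination by HOCl occurs at the electron-rich 1,1-disubstituted alkene with double-bond shift; the enone alkene is too electron-poor to react and the stereocentre is untouched.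

Step 2
Reactants: 2 10-chlorocarvone
Product: 4 (5S)-5-(3-hydroxyprop-1-en-2-yl)-2-methylcyclohex-2-en-1-one (10-hydroxycarvone), via allylic acetate 3 (not isolated)
Conditions: KOAc, Bu4NI (cat.), DMF, 50 °C; then K2CO3 (cat.), MeOH, 0 °C → rt
Reagents that add atoms: potassium acetate, CC(=O)[O-].[K+]
Why: SN2 displacement of the primary allylic chloride by a weakly basic carboxylate, then transesterification; a strongly basic oxygen nucleophile is avoided because it would enolise the ketone and cause intramolecular C-alkylation.

Step 3
Reactants: 4 10-hydroxycarvone
Product: 6 (5S)-5-(1,3-dihydroxypropan-2-yl)-2-methylcyclohex-2-en-1-one, via bis-boryl adduct 5 (not isolated)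
Conditions: 9-BBN (2.1 equiv), THF, 0 °C → rt; then aq. NaOAc, 30% H2O2, 0 °C
Reagents that add atoms: hydrogen peroxide, OO
Why: Anti-Markovnikov hydroboration–oxidation; 2-substituted terminal alkenes are the fastest substrate class for 9-BBN, so the enone should survive at controlled stoichiometry (the first equivalent is taken by the hydroxyl), and buffered peroxide avoids nucleophilic epoxidation of the enone. The new CH carbon carries two identical CH2OH arms and is not a stereocentre.

Step 4
Reactants: 6 enone diol
Product: 7 (5S)-5-(2,2-dimethyl-1,3-dioxan-5-yl)-2-methylcyclohex-2-en-1-one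
Conditions: Me2C(OMe)2, PPTS (cat.), acetone, rt
Reagents that add atoms: 2,2-dimethoxypropane, COC(C)(C)OC
Why: Acid-catalysed transacetalisation to the six-membered 1,3-dioxane; it masks C3 and C12 at the same oxidation level in one symmetric group that is stable to base, hydride, peracid and heat.

Step 5
Reactants: 7 dioxanyl enone
Product: 9 (5R,6S)-5-(2,2-dimethyl-1,3-dioxan-5-yl)-6-(hydroxymethyl)-2-methylcyclohex-2-en-1-one (5,6-trans; C5 spatially as in 1), via lithium dienolate 8 (not isolated)
Conditions: LiN(i-Pr)2, THF, −78 °C; CH2O (gas, from paraformaldehyde), −78 °C; AcOH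
Reagents that add atoms: formaldehyde, C=O
Why: Kinetic α′-deprotonation of the enone and aldol addition to monomeric formaldehyde; the electrophile enters anti to the bulky substituent on the neighbouring carbon, which sets C11a trans to C4a, the arrangement that is also thermodynamically preferred.

Step 6
Reactants: 9 hydroxymethyl enone
Product: 10 (5R,6S)-6-[(tert-butyldimethylsilyloxy)methyl]-5-(2,2-dimethyl-1,3-dioxan-5-yl)-2-methylcyclohex-2-en-1-one (5,6-trans)
Conditions: TBSCl, imidazole, DMF, 0 °C → rt
Reagents that add atoms: tert-butyldimethylsilyl chloride, CC(C)(C)[Si](C)(C)Cl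
Why: Standard silylation of a primary alcohol under weakly basic conditions, so that the β-hydroxy ketone neither fragments by retro-aldol nor eliminates.

Step 7
Reactants: 10 silyl ether enone; 11 acetaldehyde
Product: 13 6-[(tert-butyldimethylsilyloxy)methyl]-5-(2,2-dimethyl-1,3-dioxan-5-yl)-2-(1-hydroxyethyl)-2-methylcyclohexan-1-one (5,6-trans; mixture at C2 and at the carbinol carbon), via lithium enolate 12 (not isolated)
Conditions: LiBH(s-Bu)3, THF, −78 °C; then MeCHO, −78 °C; AcOH
Reagents that add atoms: none
Why: Reductive aldol: the hindered borohydride adds 1,4 to the α-methyl enone and gives the enolate regiospecifically at the methyl-bearing carbon (C7), which is trapped by the aldehyde to form the quaternary centre. Its configuration and that of the carbinol need no control, and C11a is not enolised at −78 °C.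

Step 8
Reactants: 13 β-hydroxy ketone
Product: 14 6-[(tert-butyldimethylsilyloxy)methyl]-5-(2,2-dimethyl-1,3-dioxan-5-yl)-2-methyl-2-vinylcyclohexan-1-one (5,6-trans; C2 epimers)
Conditions: Burgess reagent (MeO2CN−SO2N+Et3), toluene, 60 °C
Reagents that add atoms: none
Why: Syn-elimination through the sulfamate ester; the only β-hydrogens are on the methyl group (the other β-carbon is quaternary), so the terminal vinyl group is the only possible alkene from either carbinol epimer, and the neutral conditions exclude retro-aldol.

Step 9
Reactants: 14 α-vinyl ketone
Product: 15 3-[(tert-butyldimethylsilyloxy)methyl]-4-(2,2-dimethyl-1,3-dioxan-5-yl)-7-methyl-7-vinyloxepan-2-one (3,4-trans; C7 epimers)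
Conditions: mCPBA, NaHCO3, CH2Cl2, 0 °C → rt
Reagents that add atoms: 3-chloroperbenzoic acid, OOC(=O)c1cccc(Cl)c1
Why: Baeyer–Villiger oxidation: the quaternary allylic carbon C7 migrates in preference to the C11a methine, which is deactivated by the silyloxymethyl group, so the ring oxygen is placed between C11 and C7. The only alkene present is a monosubstituted vinyl group on a quaternary carbon, which peracids epoxidise far more slowly than they oxidise the ketone.

Step 10
Reactants: 15 vinyl lactone
Product: 16 3-[(tert-butyldimethylsilyloxy)methyl]-4-(2,2-dimethyl-1,3-dioxan-5-yl)-7-methyl-2-methylene-7-vinyloxepane (3,4-trans; C7 epimers)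
Conditions: Cp2TiMe2 (2.5 equiv), toluene, 70 °C, dark; filtration through basic Al2O3
Reagents that add atoms: Cp2TiMe2 (dimethyltitanocene), [CH3-].[CH3-].[Ti+4].[cH-]1cccc1.[cH-]1cccc1
Why: Petasis methylenation: thermally generated Cp2Ti=CH2 adds to the lactone carbonyl and cycloreverts to the exocyclic enol ether; the reagent is non-basic, so C11a is not epimerised, and lactones are standard substrates.

Step 11
Reactants: 16 2-methylene-7-vinyloxepane
Product: 17 (Z)-9-[(tert-butyldimethylsilyloxy)methyl]-8-(2,2-dimethyl-1,3-dioxan-5-yl)-5-methylcyclonon-4-en-1-one (8,9-trans; these carbons are C4a and C11a)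
Conditions: toluene (degassed, 0.01 M), Et3N (trace), base-washed sealed tube, 170 °C
Reagents that add atoms: none
Why: Concerted [3,3]-sigmatropic (aliphatic Claisen) shift of the allyl vinyl ether C10=C11–O–C7–C8=C9: C9–C10 forms while O–C7 breaks and C11 becomes the ketone. The closest known reaction type is the Claisen ring expansion of 2-methylene-6-vinyltetrahydropyrans to 4-cyclooctenones and of their oxepane homologues to 4-cyclononenones. The nine-membered ring is not closed end to end: it arises by two-carbon ring expansion of the oxepane through a bicyclic transition state in which the ring oxygen is the one-atom bridge. No stereocentre is created; C7 becomes trigonal, so both C7 epimers of 16 give the same ketone, and C4a and C11a are spectators that stay trans because nothing in the neutral medium enolises C11. The selectivity required is Z geometry at C7=C8, and it is secured by the four-carbon tether C6–C5–C4a–C11a that joins C7 to C11: only the rotamer with C6 syn to C9 lets the vinyl terminus reach C10, whereas the E transition state would need a trans double bond inside a bridged nine-membered array. The acetonide and the silyl ether are inert at this temperature and no second 1,5-diene or ene partner is present. A base-washed vessel and a trace of amine suppress acid-catalysed migration of the exocyclic enol ether double bond into the ring, which is the main competing path.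

Step 12
Reactants: 17 (Z)-cyclononenone
Product: 18 tert-butyl{[(Z)-9-(2,2-dimethyl-1,3-dioxan-5-yl)-6-methyl-2-methylenecyclonon-5-en-1-yl]methoxy}dimethylsilane (1,9-trans)
Conditions: Zn, CH2Br2, TiCl4 (pre-formed reagent), THF/CH2Cl2, 0 °C → rt
Reagents that add atoms: dibromomethane, BrCBr
Why: Lombardo methylenation with the zinc/titanium gem-dimetallic reagent; it is non-basic, so the α-stereocentre C11a of the β-silyloxy ketone neither epimerises nor eliminates, and it is known to tolerate silyl ethers and acetonides.

Step 13
Reactants: 18 protected diene
Product: 19 2-[(Z)-2-(hydroxymethyl)-6-methyl-3-methylenecyclonon-6-en-1-yl]propane-1,3-diol (ring substituents trans)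
Conditions: CSA (0.1 equiv), MeOH, 0 °C → rt
Reagents that add atoms: none
Why: Acid-catalysed methanolysis removes the acetonide and the primary silyl ether together; catalytic sulfonic acid in methanol does not protonate the 1,1-disubstituted or the trisubstituted alkene at this temperature.

Step 14
Reactants: 19 triol
Product: 21 (4aS,11aR,Z)-1-hydroxy-7-methyl-11-methylene-1,4a,5,6,9,10,11,11a-octahydrocyclonona[c]pyran-4-carbaldehyde (both C1 anomers), via trialdehyde 20 (not isolated)
Conditions: DMP (3.5 equiv), NaHCO3, CH2Cl2, 0 °C → rt
Reagents that add atoms: none
Why: The three primary alcohols are oxidised to aldehydes; the 2-substituted malondialdehyde unit on C4 enolises and its enol hydroxyl adds to the C1 aldehyde, the same ring–chain tautomerism by which iridoid dialdehydes close to dihydropyranols. Either arm of the symmetric unit gives the same ring, no C4 stereocentre ever exists, and the buffered, base-free medium leaves C11a untouched.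

Step 15
Reactants: 21 lactol
Product: 22 (1R,4aS,11aR,Z)-4-formyl-7-methyl-11-methylene-1,4a,5,6,9,10,11,11a-octahydrocyclonona[c]pyran-1-yl acetate
Conditions: Ac2O, pyridine, DMAP (cat.), CH2Cl2, 0 °C → rt
Reagents that add atoms: acetic anhydride, CC(=O)OC(C)=O
Why: Acylation of the pseudo-acid lactol traps the ring form, as in the conversion of 2-formylbenzoic acid into 3-acetoxyphthalide. The C1 configuration is set under equilibrating conditions (anomers interconvert by ring opening and acyl transfer); as in iridoid aglycones the anomer with the C1 oxygen trans to the neighbouring ring-fusion bond (here C11a–C11) is expected to dominate, and that is the target configuration.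

Step 16
Reactants: 22 acetal acetate
Product: 23 (7S,8R)-7,8-epoxide of 22 (C7–C8 oxirane, ring bonds cis)
Conditions: D-fructose-derived Shi ketone (1,2:4,5-di-O-isopropylidene-β-D-erythro-2,3-hexodiulo-2,6-pyranose, 1–3 equiv), KHSO5 (as Oxone), NaHCO3, aq. Na2EDTA, MeCN, 0 °C, pH 7–8
Reagents that add atoms: potassium peroxymonosulfate, [K+].[O-]S(=O)(=O)OO
Why: Chiral dioxirane epoxidation: the electron-rich trisubstituted C7=C8 reacts faster than the 1,1-disubstituted C11 methylene and much faster than the push–pull C3=C4, and the near-neutral buffer spares the acyloxy acetal. Syn oxygen transfer to the Z-alkene gives the cis-epoxide, and the spiro transition-state model for this ketone, applied to a 1-methylcycloalkene-type olefin (same face as in the epoxidation of 1-phenylcyclohexene), predicts the 7S,8R oxide.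

Step 17
Reactants: 23 epoxy aldehyde
Product: 25 (1R,4aS,7S,8R,11aR)-7,8-epoxy-4-[(1S)-1-hydroxybut-3-en-1-yl] analogue of 22 (C12 = S), via borinate ester 24 (not isolated)
Conditions: (−)-Ipc2B(allyl) (1.5 equiv), Et2O, −78 °C; then pH 7 buffer, MeOH, 30% H2O2, 0 °C
Reagents that add atoms: (−)-B-allyldiisopinocampheylborane (from (+)-α-pinene), C=CCB([C@@H]1C[C@@H]2C[C@H]([C@H]1C)C2(C)C)[C@@H]1C[C@@H]2C[C@H]([C@H]1C)C2(C)C
Why: Allylboration through a closed six-membered chair transition state; the (+)-α-pinene-derived reagent adds to the Si face of the aldehyde, which gives 12S under reagent control. The reagent adds only 1,2 and needs no Lewis acid, so the epoxide, the acyloxy acetal and the enol ether are not activated.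

Step 18
Reactants: 25 homoallylic alcohol
Product: 26 12-O-acetate of 25 (1,12-diacetate with a terminal vinyl group)
Conditions: Ac2O, pyridine, DMAP (cat.), CH2Cl2, 0 °C
Reagents that add atoms: acetic anhydride, CC(=O)OC(C)=O
Why: Standard acylation of a secondary alcohol under mildly basic conditions, which avoids ionisation of the C12–O bond next to the enol ether; the configuration at C12 is retained.

Step 19
Reactants: 26 diacetate; 27 methyl methacrylate
Product: 28 CNP0184381.3 (target)
Conditions: 27 (10 equiv), second-generation Hoveyda–Grubbs catalyst RuCl2(=CH–C6H4-2-O-i-Pr)(H2IMes) (5 mol%), CH2Cl2, 40 °C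
Reagents that add atoms: none
Why: Cross-metathesis of the monosubstituted terminal alkene with the methacrylate; the exocyclic 1,1-disubstituted alkene and the trisubstituted enol ether are too hindered to enter the cycle, the epoxide and esters are tolerated, and α-methyl enoates form with the ester trans to the chain, which is the required E geometry. No ring stereocentre is touched, so C1, C4a, C7, C8, C11a and C12 are carried over unchanged from 26.

## Compound list

1 | (S)-carvone | CC1=CC[C@H](C(C)=C)CC1=O | starting material
2 | (5S)-5-(3-chloroprop-1-en-2-yl)-2-methylcyclohex-2-en-1-one | CC1=CC[C@H](C(=C)CCl)CC1=O | intermediate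
3 | 2-[(1S)-4-methyl-5-oxocyclohex-3-en-1-yl]prop-2-en-1-yl acetate (not isolated) | CC1=CC[C@H](C(=C)COC(C)=O)CC1=O | intermediate
4 | (5S)-5-(3-hydroxyprop-1-en-2-yl)-2-methylcyclohex-2-en-1-one | CC1=CC[C@H](C(=C)CO)CC1=O | intermediate
5 | O-boryl, C-boryl bis(9-borabicyclo[3.3.1]nonan-9-yl) adduct of 4 (not isolated; side-chain CH is a mixture) | CC1=CC[C@H](C(COB2C3CCCC2CCC3)CB2C3CCCC2CCC3)CC1=O | intermediate
6 | (5S)-5-(1,3-dihydroxypropan-2-yl)-2-methylcyclohex-2-en-1-one | CC1=CC[C@H](C(CO)CO)CC1=O | intermediate
7 | (5S)-5-(2,2-dimethyl-1,3-dioxan-5-yl)-2-methylcyclohex-2-en-1-one | CC1=CC[C@H](C2COC(C)(C)OC2)CC1=O | intermediate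
8 | lithium α′-dienolate of 7 (not isolated) | CC1=CC[C@H](C2COC(C)(C)OC2)C=C1[O-].[Li+] | intermediate
9 | (5R,6S)-5-(2,2-dimethyl-1,3-dioxan-5-yl)-6-(hydroxymethyl)-2-methylcyclohex-2-en-1-one (5,6-trans) | O=C1C(C)=CC[C@H](C2COC(C)(C)OC2)[C@H]1CO | intermediate
10 | (5R,6S)-6-[(tert-butyldimethylsilyloxy)methyl]-5-(2,2-dimethyl-1,3-dioxan-5-yl)-2-methylcyclohex-2-en-1-one (5,6-trans) | O=C1C(C)=CC[C@H](C2COC(C)(C)OC2)[C@H]1CO[Si](C)(C)C(C)(C)C | intermediate
11 | acetaldehyde | CC=O | starting material
12 | lithium enolate from conjugate reduction of 10 (not isolated) | [Li+].[O-]C1=C(C)CC[C@H](C2COC(C)(C)OC2)[C@H]1CO[Si](C)(C)C(C)(C)C | intermediate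
13 | 6-[(tert-butyldimethylsilyloxy)methyl]-5-(2,2-dimethyl-1,3-dioxan-5-yl)-2-(1-hydroxyethyl)-2-methylcyclohexan-1-one (5,6-trans; mixture at C2 and carbinol) | O=C1C(C)(C(C)O)CC[C@H](C2COC(C)(C)OC2)[C@H]1CO[Si](C)(C)C(C)(C)C | intermediate
14 | 6-[(tert-butyldimethylsilyloxy)methyl]-5-(2,2-dimethyl-1,3-dioxan-5-yl)-2-methyl-2-vinylcyclohexan-1-one (5,6-trans; C2 epimers) | O=C1C(C)(C=C)CC[C@H](C2COC(C)(C)OC2)[C@H]1CO[Si](C)(C)C(C)(C)C | intermediate
15 | 3-[(tert-butyldimethylsilyloxy)methyl]-4-(2,2-dimethyl-1,3-dioxan-5-yl)-7-methyl-7-vinyloxepan-2-one (3,4-trans; C7 epimers) | O=C1OC(C)(C=C)CC[C@H](C2COC(C)(C)OC2)[C@H]1CO[Si](C)(C)C(C)(C)C | intermediate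
16 | 3-[(tert-butyldimethylsilyloxy)methyl]-4-(2,2-dimethyl-1,3-dioxan-5-yl)-7-methyl-2-methylene-7-vinyloxepane (3,4-trans; C7 epimers) | C=C1OC(C)(C=C)CC[C@H](C2COC(C)(C)OC2)[C@H]1CO[Si](C)(C)C(C)(C)C | intermediate
17 | (Z)-9-[(tert-butyldimethylsilyloxy)methyl]-8-(2,2-dimethyl-1,3-dioxan-5-yl)-5-methylcyclonon-4-en-1-one (8,9-trans) | O=C1CC/C=C(C)\CC[C@H](C2COC(C)(C)OC2)[C@H]1CO[Si](C)(C)C(C)(C)C | intermediate
18 | tert-butyl{[(Z)-9-(2,2-dimethyl-1,3-dioxan-5-yl)-6-methyl-2-methylenecyclonon-5-en-1-yl]methoxy}dimethylsilane (1,9-trans) | C=C1CC/C=C(C)\CC[C@H](C2COC(C)(C)OC2)[C@H]1CO[Si](C)(C)C(C)(C)C | intermediate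
19 | 2-[(Z)-2-(hydroxymethyl)-6-methyl-3-methylenecyclonon-6-en-1-yl]propane-1,3-diol (ring substituents trans) | C=C1CC/C=C(C)\CC[C@H](C(CO)CO)[C@H]1CO | intermediate
20 | 2-[(Z)-2-formyl-6-methyl-3-methylenecyclonon-6-en-1-yl]propanedial (not isolated) | C=C1CC/C=C(C)\CC[C@H](C(C=O)C=O)[C@H]1C=O | intermediate
21 | (4aS,11aR,Z)-1-hydroxy-7-methyl-11-methylene-1,4a,5,6,9,10,11,11a-octahydrocyclonona[c]pyran-4-carbaldehyde (C1 anomers) | C=C1CC/C=C(C)\CC[C@@H]2C(C=O)=COC(O)[C@@H]12 | intermediate
22 | (1R,4aS,11aR,Z)-4-formyl-7-methyl-11-methylene-1,4a,5,6,9,10,11,11a-octahydrocyclonona[c]pyran-1-yl acetate | C=C1CC/C=C(C)\CC[C@@H]2C(C=O)=CO[C@H](OC(C)=O)[C@@H]12 | intermediate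
23 | (7S,8R)-7,8-epoxide of 22 | C=C1CC[C@H]2O[C@@]2(C)CC[C@@H]2C(C=O)=CO[C@H](OC(C)=O)[C@@H]12 | intermediate
24 | diisopinocampheylborinate of 25 (not isolated) | C=C1CC[C@H]2O[C@@]2(C)CC[C@@H]2C([C@H](CC=C)OB([C@@H]3C[C@@H]4C[C@H]([C@H]3C)C4(C)C)[C@@H]3C[C@@H]4C[C@H]([C@H]3C)C4(C)C)=CO[C@H](OC(C)=O)[C@@H]12 | intermediate
25 | 1-acetoxy-7,8-epoxy-4-[(1S)-1-hydroxybut-3-en-1-yl] bicycle (1R,4aS,7S,8R,11aR) | C=C1CC[C@H]2O[C@@]2(C)CC[C@@H]2C([C@H](CC=C)O)=CO[C@H](OC(C)=O)[C@@H]12 | intermediate
26 | 1,12-diacetate of the C12 but-3-enyl compound (12S) | C=C1CC[C@H]2O[C@@]2(C)CC[C@@H]2C([C@H](CC=C)OC(C)=O)=CO[C@H](OC(C)=O)[C@@H]12 | intermediate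
27 | methyl methacrylate | C=C(C)C(=O)OC | starting material
28 | CNP0184381.3 (1R,4aS,7S,8R,11aR,12S) | C=C1CC[C@H]2O[C@@]2(C)CC[C@@H]2C([C@H](C/C=C(\C)C(=O)OC)OC(C)=O)=CO[C@H](OC(C)=O)[C@@H]12 | target

## Step count and least certain steps

Total: 19 steps. Longest linear sequence: 19 steps (1 to 28); 11 and 27 are purchased and enter in steps 7 and 19.

Step 11 (key step). The exocyclic enol ether may isomerise into the ring or hydrolyse on adventitious acid before it rearranges, because the seven-to-nine expansion needs a higher temperature than the six-to-eight case. One C7 epimer may also react more slowly, or some E-alkene may form if the transition state is less constrained than assumed. Fallback: starting from 16, the rearrangement is promoted by Al(i-Bu)3 in CH2Cl2 at −78 → 0 °C. Coordination of the ring oxygen advances C7–O cleavage so that C9–C10 bonding occurs below room temperature, and the aluminium reagent then reduces the new ketone by β-hydride transfer. This gives the (Z)-cyclononenol F1 (C11 epimers), which DMP oxidises to 17, where the route is rejoined. The activation changes from thermal pericyclic to Lewis-acid charge acceleration, and the enol ether is never heated.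

Step 3. The dialkylborane may reduce the enone carbonyl in competition with hydroboration, because the alkoxyborane formed first slows the alkene slightly and the reagent is in excess locally. Fallback: starting from 4, an excess of 9-BBN (3.5 equiv, rt) is used on purpose so that alkene hydroboration and 1,2-reduction of the enone both go to completion. The same buffered oxidation gives the allylic alcohol triol F2 (carbinol epimers). MnO2 in CH2Cl2 then oxidises only the allylic alcohol and returns the route to 6.

Step 14. Three things may go wrong: over-oxidation of the enolised malondialdehyde unit by the hypervalent iodine reagent, dehydration of the mono-oxidised β-hydroxy aldehyde to a 2-substituted acrolein, or a ring–chain equilibrium that does not favour the lactol. Fallback: the pyran is closed at the alcohol oxidation level and unsaturated afterwards, starting from 18. Bu4NF removes the silyl group to give the alcohol F3, and DMP then gives the C1 aldehyde F4. CSA in MeOH exchanges the acetonide and closes the cyclic methyl acetal F5 (O2–C3 formed as an ether, C12 as free CH2OH). DMP gives the aldehyde F6, and IBX in DMSO at 70 °C dehydrogenates C3–C4 to the vinylogous formate F7. PPTS in acetone/H2O finally hydrolyses the methyl acetal to 21, where the route is rejoined.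

Step 16. The conformational bias of the bicyclic nine-membered ring may oppose the reagent and erode facial selectivity. The C11 methylene may compete. The peroxymonosulfate may oxidise the aldehyde, or the anomeric acetate may hydrolyse in the aqueous buffer, during a slow reaction. Fallback: the epoxidation is moved ahead of pyran formation, starting from 19. The triol has no base-labile group and no aldehyde, so the standard K2CO3-buffered protocol with catalytic ketone can be used on the more flexible monocyclic diene to give the epoxy triol F8. DMP then gives the epoxy trialdehyde F9, which closes to the epoxy lactol F10. Acetylation as in step 15 gives 23, where the route is rejoined.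

Step 17. Addition to the electron-rich vinylogous formate carbonyl may be slow, the intrinsic facial preference of the aldehyde may oppose the reagent, or the C12–O bond next to the enol ether may ionise during oxidative work-up. Fallback: the whole side chain is attached in one C–C bond formation by a vinylogous Mukaiyama aldol. Commercial methyl tiglate is converted with LiN(i-Pr)2, DMPU and TBSCl into the silyl dienolate F11. This adds through its γ-carbon to 23 at −78 °C under BF3·OEt2, or under a stoichiometric tryptophan-derived oxazaborolidinone if reagent control is needed, to give the C12 alcohol F12 with the complete E-configured chain. Acetylation as in step 18 gives 28 directly, so steps 18 and 19 fall away. This fallback accepts a Lewis acid in the presence of the epoxide, which the main route avoids.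

## Further compounds

F1 | step 11 | (Z)-9-[(tert-butyldimethylsilyloxy)methyl]-8-(2,2-dimethyl-1,3-dioxan-5-yl)-5-methylcyclonon-4-en-1-ol (8,9-trans; C1 epimers) | OC1CC/C=C(C)\CC[C@H](C2COC(C)(C)OC2)[C@H]1CO[Si](C)(C)C(C)(C)C
F2 | step 3 | 2-[(1S)-5-hydroxy-4-methylcyclohex-3-en-1-yl]propane-1,3-diol (carbinol epimers) | CC1=CC[C@H](C(CO)CO)CC1O
F3 | step 14 | [(Z)-9-(2,2-dimethyl-1,3-dioxan-5-yl)-6-methyl-2-methylenecyclonon-5-en-1-yl]methanol (1,9-trans) | C=C1CC/C=C(C)\CC[C@H](C2COC(C)(C)OC2)[C@H]1CO
F4 | step 14 | (Z)-9-(2,2-dimethyl-1,3-dioxan-5-yl)-6-methyl-2-methylenecyclonon-5-ene-1-carbaldehyde (1,9-trans) | C=C1CC/C=C(C)\CC[C@H](C2COC(C)(C)OC2)[C@H]1C=O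
F5 | step 14 | [(4aR,11aR,Z)-1-methoxy-7-methyl-11-methylene-1,3,4,4a,5,6,9,10,11,11a-decahydrocyclonona[c]pyran-4-yl]methanol (C1 and C4 mixtures) | C=C1CC/C=C(C)\CC[C@@H]2C(CO)COC(OC)[C@@H]12
F6 | step 14 | (4aS,11aR,Z)-1-methoxy-7-methyl-11-methylene-1,3,4,4a,5,6,9,10,11,11a-decahydrocyclonona[c]pyran-4-carbaldehyde (C1 and C4 mixtures) | C=C1CC/C=C(C)\CC[C@@H]2C(C=O)COC(OC)[C@@H]12
F7 | step 14 | (4aS,11aR,Z)-1-methoxy-7-methyl-11-methylene-1,4a,5,6,9,10,11,11a-octahydrocyclonona[c]pyran-4-carbaldehyde (C1 anomers) | C=C1CC/C=C(C)\CC[C@@H]2C(C=O)=COC(OC)[C@@H]12
F8 | step 16 | (7S,8R)-7,8-epoxide of triol 19 | C=C1CC[C@H]2O[C@@]2(C)CC[C@H](C(CO)CO)[C@H]1CO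
F9 | step 16 | (7S,8R)-7,8-epoxide of trialdehyde 20 | C=C1CC[C@H]2O[C@@]2(C)CC[C@H](C(C=O)C=O)[C@H]1C=O
F10 | step 16 | (7S,8R)-7,8-epoxide of lactol 21 (C1 anomers) | C=C1CC[C@H]2O[C@@]2(C)CC[C@@H]2C(C=O)=COC(O)[C@@H]12
F11 | step 17 | tert-butyl[(1-methoxy-2-methylbuta-1,3-dien-1-yl)oxy]dimethylsilane | C=CC(C)=C(OC)O[Si](C)(C)C(C)(C)C
F12 | step 17 | 12-hydroxy precursor of 28 (12S, E side chain, C1 acetate) | C=C1CC[C@H]2O[C@@]2(C)CC[C@@H]2C([C@H](C/C=C(\C)C(=O)OC)O)=CO[C@H](OC(C)=O)[C@@H]12
A1 | alternative 1 | 6-substituted 2,2-dimethyl-4H-1,3-dioxin-4-one carrying the C7–C8 epoxide, the C4a=C4 unsaturated nitrile and the C3 allylic alcohol (alkene geometry left open) | CC1(C)OC(CC[C@H]2O[C@@]2(C)CCC=C(CO)C#N)=CC(=O)O1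
A2 | alternative 1 | epoxy cyclonona-fused β-keto δ-lactone nitrile | O=C1CC[C@H]2O[C@@]2(C)CC[C@@H]2[C@@H](C#N)COC(=O)[C@@H]12
A3 | alternative 2 | dihydropyran methyl acetal with the C5 bis(phenylsulfonyl)methyl group and the C8 allylic methyl carbonate (C8 epimers) | O=S(=O)(c1ccccc1)C(S(=O)(=O)c1ccccc1)[C@@H]1C=CO[C@H](OC)[C@H]1C(=C)CCC(OC(=O)OC)C(C)=C
A4 | alternative 2 | 5,5-bis(phenylsulfonyl) cyclonona-fused dihydropyran acetal | C=C1CC/C=C(C)\CC(S(=O)(=O)c3ccccc3)(S(=O)(=O)c3ccccc3)[C@@H]2C=CO[C@H](OC)[C@@H]12
A5 | alternative 3 | dihydropyran ester with the C4a vinyl group, the C11 dioxolane and the (Z)-C7 iodoalkene | C=C[C@@H]1C(C(=O)OC)=CO[C@H](OC)[C@H]1C1(OCCO1)CC/C=C(C)\I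
A6 | alternative 3 | cyclonona-fused dihydropyran ester, C11 dioxolane | C12(OCCO1)CC/C=C(C)\CC[C@@H]3C(C(=O)OC)=CO[C@H](OC)[C@@H]23
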